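**Retrosynthetic overview**
- Target 9 (5-hydroxyatranorin) ⇒ atranorin 5. The aryl C5–O bond of ring A is made last, by C–H acyloxylation with phthaloyl peroxide 7 and self-cleavage of the half ester 8.
- 5 ⇒ haematommic acid 3 + atraric acid 4. This is the depside ester C–O bond, formed without protecting groups.
- 3 ⇒ methyl orsellinate 1, by C3 formylation (2) and then ester cleavage. 7 ⇒ phthaloyl dichloride 6.
- No ring of the target is built. Ring A is bought in 1 and ring B in 4, and the two are joined in step 3.

Assumption: the SMILES holds no stereocentre, stereogenic axis or double-bond isomerism, so the target is achiral and nothing has to be set or resolved.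

Compounds 1, 4 and 6 are catalogue chemicals, and 4 is a bulk oakmoss odorant.

**Step 1**
Reactants: 1 methyl orsellinate (methyl 2,4-dihydroxy-6-methylbenzoate)
Product: 2 methyl haematommate (methyl 3-formyl-2,4-dihydroxy-6-methylbenzoate)
Conditions: Cl2CHOMe (1.2 equiv), TiCl4 (3 equiv), CH2Cl2, −10 to 0 °C, 2 h; then dilute aq. HCl, 20 °C; crystallise
Reagents that add atoms: dichloromethyl methyl ether, COC(Cl)Cl; water, O
Why: In this Rieche formylation (electrophilic aromatic substitution) the titanium phenoxide/salicylate chelate steers the oxocarbenium electrophile to C3, the carbon ortho to both oxygens, hydrolysis of the alpha-chloro ether gives the aldehyde, and the minor 5-formyl isomer stays in the mother liquor.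

**Step 2**
Reactants: 2 methyl haematommate
Product: 3 haematommic acid (3-formyl-2,4-dihydroxy-6-methylbenzoic acid)
Conditions: conc. H2SO4, 0 to 20 °C, 3 h; pour onto ice, filter
Reagents that add atoms: water, O
Why: Di-ortho-substituted, electron-rich benzoates ionise in cold concentrated H2SO4 to the acylium ion (AAC1 ester cleavage, as with mesitoates), and water captures it on quenching, so the hindered ester falls without base or heat and the chelated aldehyde is untouched.

**Step 3**
Reactants: 3 haematommic acid; 4 atraric acid (methyl 2,4-dihydroxy-3,6-dimethylbenzoate, 1.5 equiv)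
Product: 5 atranorin (methyl 4-[(3-formyl-2,4-dihydroxy-6-methylbenzoyl)oxy]-2-hydroxy-3,6-dimethylbenzoate)
Conditions: N,N'-dicyclohexylcarbodiimide (1.1 equiv), toluene, 20 °C, 20 h; filter, chromatograph
Reagents that add atoms: none
Why: In this carbodiimide esterification the O-acylisourea of 3 is taken by the only unchelated phenol present, the 4-OH of 4, because the 2-OH groups of both partners and the 4-OH of 3 are tied up in hydrogen bonds to ortho carbonyl groups.

**Step 4**
Reactants: 6 phthaloyl dichloride (benzene-1,2-dicarbonyl dichloride)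
Product: 7 phthaloyl peroxide (2,3-benzodioxine-1,4-dione)
Conditions: 2Na2CO3·3H2O2 (sodium percarbonate, excess), CH2Cl2, 20 °C, 5 h; filter, concentrate cold behind a shield, keep as a CH2Cl2 solution (shock- and heat-sensitive, gram scale at most)
Reagents that add atoms: sodium percarbonate (delivers H2O2), [Na+].[Na+].[Na+].[Na+].[O-]C([O-])=O.[O-]C([O-])=O.OO.OO.OO
Why: Double nucleophilic acyl substitution of the bis(acid chloride) by hydrogen peroxide released from the solid closes the six-membered cyclic diacyl peroxide, while the carbonate takes up the HCl (known preparation type).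

**Step 5**
Reactants: 5 atranorin; 7 phthaloyl peroxide (1.0 equiv)
Product: 9 5-hydroxyatranorin (methyl 4-[(3-formyl-2,4,5-trihydroxy-6-methylbenzoyl)oxy]-2-hydroxy-3,6-dimethylbenzoate; target), via atranorin 5-O-hydrogen phthalate 8 (not isolated)
Conditions: 1,1,1,3,3,3-hexafluoropropan-2-ol (HFIP)/CH2Cl2 1:1, 25 °C, dark, Ar, 6 h; then THF and degassed NaH2PO4/Na2HPO4 buffer (pH 7), 25 °C, 2 h, Ar; then dilute HCl to pH 2, extract
Reagents that add atoms: phthaloyl peroxide 7, O=C1OOC(=O)c2ccccc12
Why: Proposed new method: hydroxyl-steered C–H acyloxylation of an unprotected, chelated polyphenol by a cyclic diacyl peroxide, followed by neutral self-cleavage of the new ester; HFIP hydrogen-bonds to 7 and lowers its O–O sigma* orbital, and C5 of ring A is the only free ring carbon that is ortho to one free OH, para to a second and meta to both acyl groups, whereas C5' of ring B has one free OH and only a weakly donating acyloxy group (summed sigma-plus about 0.4 units less negative), so either direct attack of C5 on a peroxide oxygen or O-attack by the 4-OH followed by a [3,3] shift (C3 being blocked) gives the same dienone, which tautomerises to 8, whose new acyloxy group deactivates ring A against further oxidation to the quinone; at pH 7 the pendant carboxylate of 8 attacks its own ester carbonyl through a five-membered transition state and expels the C5 phenoxide as phthalic anhydride forms and then hydrolyses, while the di-ortho-substituted depside and methyl esters, which lack such a neighbour, stay intact; the closest known reaction types are arene C–H hydroxylation with phthaloyl peroxide on alkyl- and alkoxyarenes and the ortho-benzoyloxylation of simple phenols with dibenzoyl peroxide, neither of which has been shown on free formyl-resorcinol depsides or used to choose between two phenolic rings.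

**Compound list**
1 | methyl orsellinate (methyl 2,4-dihydroxy-6-methylbenzoate) | COC(=O)c1c(C)cc(O)cc1O | starting material
2 | methyl haematommate (methyl 3-formyl-2,4-dihydroxy-6-methylbenzoate) | COC(=O)c1c(C)cc(O)c(C=O)c1O | intermediate
3 | haematommic acid (3-formyl-2,4-dihydroxy-6-methylbenzoic acid) | OC(=O)c1c(C)cc(O)c(C=O)c1O | intermediate
4 | atraric acid (methyl 2,4-dihydroxy-3,6-dimethylbenzoate) | COC(=O)c1c(C)cc(O)c(C)c1O | starting material
5 | atranorin | COC(=O)c1c(C)cc(OC(=O)c2c(C)cc(O)c(C=O)c2O)c(C)c1O | intermediate
6 | phthaloyl dichloride | ClC(=O)c1ccccc1C(Cl)=O | starting material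
7 | phthaloyl peroxide (2,3-benzodioxine-1,4-dione) | O=C1OOC(=O)c2ccccc12 | intermediate
8 | atranorin 5-O-hydrogen phthalate (methyl 4-{[5-(2-carboxybenzoyloxy)-3-formyl-2,4-dihydroxy-6-methylbenzoyl]oxy}-2-hydroxy-3,6-dimethylbenzoate) | COC(=O)c1c(C)cc(OC(=O)c2c(C)c(OC(=O)c3ccccc3C(=O)O)c(O)c(C=O)c2O)c(C)c1O | intermediate
9 | 5-hydroxyatranorin (methyl 4-[(3-formyl-2,4,5-trihydroxy-6-methylbenzoyl)oxy]-2-hydroxy-3,6-dimethylbenzoate), achiral | COC(=O)c1c(C)cc(OC(=O)c2c(C)c(O)c(O)c(C=O)c2O)c(C)c1O | target

**Step count**
- Total steps: 5 (four on the main line plus the one-step preparation of oxidant 7).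
- Longest linear sequence: 4 (1 → 2 → 3 → 5 → 9).

**Steps most likely to fail**

Risk 1, step 5 (the new step). Possible failures are attack on ring B, over-oxidation to the hydroxyquinone, or no reaction. The fallback uses known chemistry only, sets out from 2 and comes back at 9. The C5 oxygen is installed before the union and carried through as a benzyl ether. Elbs persulfate oxidation of 2 (K2S2O8, aq. NaOH, 5 to 20 °C) attacks the free carbon para to the chelated 2-OH, as it does in resacetophenone and 2,4-dihydroxybenzaldehyde, and gives the potassium 5-sulfate of methyl haematommate F1. Hot dilute HCl hydrolyses this to methyl 3-formyl-2,4,5-trihydroxy-6-methylbenzoate F2. BnBr (2.1 equiv)/K2CO3/DMF alkylates the 4- and 5-OH and leaves the doubly chelated 2-OH, giving methyl 4,5-bis(benzyloxy)-3-formyl-2-hydroxy-6-methylbenzoate F3. KOH in aq. DMSO at 90 °C saponifies it to 4,5-bis(benzyloxy)-3-formyl-2-hydroxy-6-methylbenzoic acid F4. (CF3CO)2O in toluene joins F4 to the 4-OH of 4 to give 4,5-di-O-benzyl-5-hydroxyatranorin F5. H2 (1 atm), 10% Pd/C, EtOAc then removes both benzyl groups and gives 9.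

Risk 2, step 3 (unprotected carbodiimide union). Possible failures are self-acylation at the ring A 4-OH, N-acylurea formation, or low conversion of the hindered acid. The fallback sets out from 2 and comes back at 5. It masks the competing phenol and couples through a mixed anhydride. BnBr (1.05 equiv)/K2CO3/acetone gives methyl 4-(benzyloxy)-3-formyl-2-hydroxy-6-methylbenzoate F6. KOH in aq. DMSO at 90 °C gives 4-(benzyloxy)-3-formyl-2-hydroxy-6-methylbenzoic acid F7. (CF3CO)2O in toluene with 4 gives 4-O-benzylatranorin F8. H2 (1 atm), 10% Pd/C, EtOAc gives 5, and the chelated aldehyde survives a short hydrogenolysis.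

Risk 3, step 2 (ester cleavage in H2SO4). Possible failures are sulfonation at C5, protodecarboxylation to atranol, or deformylation. The fallback sets out from 1 and comes back at 3. Before the aldehyde is present, the ester is exchanged for one that is removed by neutral hydrogenolysis. Compound 1 is saponified briefly (aq. NaOH, 80 °C, N2, acidified at 0 °C) to orsellinic acid F9, which can also be bought. BnBr/KHCO3/DMF alkylates only the carboxylate to give benzyl orsellinate F10. Formylation as in step 1, but held at −20 °C, gives benzyl haematommate F11. H2 (1 atm), 10% Pd/C, EtOAc, stopped after one equivalent, gives 3.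

**Further compounds**
F1 | step 5 | potassium 5-sulfate of methyl haematommate | COC(=O)c1c(C)c(OS(=O)(=O)[O-])c(O)c(C=O)c1O.[K+]
F2 | step 5 | methyl 3-formyl-2,4,5-trihydroxy-6-methylbenzoate | COC(=O)c1c(C)c(O)c(O)c(C=O)c1O
F3 | step 5 | methyl 4,5-bis(benzyloxy)-3-formyl-2-hydroxy-6-methylbenzoate | COC(=O)c1c(C)c(OCc2ccccc2)c(OCc2ccccc2)c(C=O)c1O
F4 | step 5 | 4,5-bis(benzyloxy)-3-formyl-2-hydroxy-6-methylbenzoic acid | OC(=O)c1c(C)c(OCc2ccccc2)c(OCc2ccccc2)c(C=O)c1O
F5 | step 5 | 4,5-di-O-benzyl-5-hydroxyatranorin | COC(=O)c1c(C)cc(OC(=O)c2c(C)c(OCc3ccccc3)c(OCc3ccccc3)c(C=O)c2O)c(C)c1O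
F6 | step 3 | methyl 4-(benzyloxy)-3-formyl-2-hydroxy-6-methylbenzoate | COC(=O)c1c(C)cc(OCc2ccccc2)c(C=O)c1O
F7 | step 3 | 4-(benzyloxy)-3-formyl-2-hydroxy-6-methylbenzoic acid | OC(=O)c1c(C)cc(OCc2ccccc2)c(C=O)c1O
F8 | step 3 | 4-O-benzylatranorin | COC(=O)c1c(C)cc(OC(=O)c2c(C)cc(OCc3ccccc3)c(C=O)c2O)c(C)c1O
F9 | step 2 | orsellinic acid | OC(=O)c1c(C)cc(O)cc1O
F10 | step 2 | benzyl orsellinate | O=C(OCc1ccccc1)c1c(C)cc(O)cc1O
F11 | step 2 | benzyl haematommate | O=C(OCc1ccccc1)c1c(C)cc(O)c(C=O)c1O
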